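**Assumption:** the SMILES is taken exactly as written, i.e. a cis-fused oxepane–cyclohexane (5aS,6S,7R,9aR) joined to a (1S,3aS,5R,8aS)-hydroazulene; compounds 1, 4, 15, 16 and 19 are bought. Nothing here has been run; the stereochemical outcomes of steps 7, 9 and 18 are predictions from models.

## Retrosynthetic overview

1. Target ⇐ oxidation of the C-3 carbinol ⇐ union of vinyl fragment 14 (oxepane–cyclohexane) with allylic ester 28 (hydroazulene) by a new copper-catalysed, phosphine-directed syn-SN2′ B-alkyl coupling that makes the azulene C5–CH2 bond and sets C-5.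
2. Fragment 14: the cyclohexenone ring is bought (1). CBS reduction sets C-9a, the oxepane is closed second by 7-endo epoxide opening, then cuprate addition/Michael trapping and MeMgBr set C-5a, C-6 and C-7.
3. Fragment 28: cyclopentenone by Stetter reaction/aldol condensation, asymmetric methyl addition sets C-1, the seven-membered ring follows by RCM, and OH-directed hydrogenation sets the cis ring fusion.
4. Ring order: six-membered ring (given) → oxepane; five-membered ring → seven-membered ring; the fragments are joined last.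

## Route

Step 1
Reactants: 1 1,4-dioxaspiro[4.5]dec-6-en-8-one
Product: 2 7-iodo-1,4-dioxaspiro[4.5]dec-6-en-8-one
Conditions: I2, pyridine/CH2Cl2, 0 °C → rt
Reagents that add atoms: iodine, SMILES II
Why: Pyridine-mediated α-iodination of the enone (addition–elimination) installs the handle for cross-coupling at the future C-5a; no stereocentre is formed.

Step 2
Reactants: 2 7-iodo-1,4-dioxaspiro[4.5]dec-6-en-8-one
Product: 3 (8R)-7-iodo-1,4-dioxaspiro[4.5]dec-6-en-8-ol
Conditions: (S)-2-methyl-CBS-oxazaborolidine (10 mol %), BH3·SMe2, THF, −20 °C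
Reagents that add atoms: none
Why: Corey–Bakshi–Shibata reduction in which the α-iodovinyl side acts as the large group, so hydride is delivered to one face and the carbinol (future C-9a) is set as R.

Step 3
Reactants: 3 (8R)-7-iodo-1,4-dioxaspiro[4.5]dec-6-en-8-ol; 4 4-methylpenta-1,3-diene
Product: 6 (8R)-7-(4-methylpent-3-en-1-yl)-1,4-dioxaspiro[4.5]dec-6-en-8-ol, via alkylborane 5 (not isolated)
Conditions: 4, 9-BBN, THF, 0 °C → rt; then 3, PdCl2(dppf) (5 mol %), 3 M aq. NaOH, DMF, rt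
Reagents that add atoms: none
Why: Anti-Markovnikov hydroboration of the terminal alkene of the diene followed by B-alkyl Suzuki–Miyaura coupling with the vinyl iodide attaches the homoprenyl chain without touching the carbinol centre.

Step 4
Reactants: 6 (8R)-7-(4-methylpent-3-en-1-yl)-1,4-dioxaspiro[4.5]dec-6-en-8-ol
Product: 7 (4R)-4-hydroxy-3-(4-methylpent-3-en-1-yl)cyclohex-2-en-1-one
Conditions: PPTS (cat.), acetone/H2O, 40 °C
Reagents that add atoms: water, SMILES O
Why: Acid-catalysed ketal hydrolysis unmasks the γ-hydroxy enone, placing the chain on the β-carbon and the hydroxyl on the γ-carbon.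

Step 5
Reactants: 7 (4R)-4-hydroxy-3-(4-methylpent-3-en-1-yl)cyclohex-2-en-1-one
Product: 8 (4R)-3-{2-[(2R)-3,3-dimethyloxiran-2-yl]ethyl}-4-hydroxycyclohex-2-en-1-one
Conditions: D-fructose-derived Shi ketone (30 mol %), Oxone (2KHSO5·KHSO4·K2SO4), K2CO3, Bu4NHSO4, MeCN/(MeO)2CH2/aq. buffer, 0 °C
Reagents that add atoms: potassium peroxymonosulfate, SMILES [K+].[O-]S(=O)(=O)OO
Why: Shi asymmetric epoxidation attacks only the electron-rich trisubstituted alkene (the enone alkene is inert) and gives one epoxide diastereomer; this centre later becomes the ketone carbon, so its sense is immaterial.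

Step 6
Reactants: 8 (4R)-3-{2-[(2R)-3,3-dimethyloxiran-2-yl]ethyl}-4-hydroxycyclohex-2-en-1-one
Product: 10 (3R,9aR)-3-[(tert-butyldimethylsilyl)oxy]-2,2-dimethyl-2,3,4,5,9,9a-hexahydrobenzo[b]oxepin-7(8H)-one, via oxepanol 9 (not isolated)
Conditions: BF3·OEt2 (0.3 equiv), CH2Cl2, −78 °C; then 2,6-lutidine, TBSOTf, −78 → 0 °C
Reagents that add atoms: tert-butyldimethylsilyl trifluoromethanesulfonate, SMILES CC(C)(C)[Si](C)(C)OS(=O)(=O)C(F)(F)F
Why: Lewis-acid-promoted 7-endo-tet epoxide opening by the allylic hydroxyl at the tertiary (cation-stabilising) carbon closes the oxepane with C-3 unchanged (its C–O bond is not broken), and silylation masks the new secondary alcohol.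

Step 7
Reactants: 10 (3R,9aR)-3-[(tert-butyldimethylsilyl)oxy]-2,2-dimethyl-2,3,4,5,9,9a-hexahydrobenzo[b]oxepin-7(8H)-one
Product: 12 (3R,5aS,6S,9aR)-3-[(tert-butyldimethylsilyl)oxy]-2,2,5a-trimethyl-6-[2-(phenylsulfinyl)ethyl]octahydrobenzo[b]oxepin-7(2H)-one, via lithium enolate 11 (not isolated)
Conditions: Me2CuLi (CuI + 2 MeLi), Et2O, −78 → −20 °C; then phenyl vinyl sulfoxide, THF/HMPA, −78 → 0 °C; aq. NH4Cl
Reagents that add atoms: lithium dimethylcuprate, SMILES [Li+].C[Cu-]C; phenyl vinyl sulfoxide, SMILES C=CS(=O)c1ccccc1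
Why: Cuprate 1,4-addition puts methyl on the ring-fusion carbon anti to the allylic C–O bond (cis-fused, C-5a), and Michael addition of the regiodefined enolate to the vinyl sulfoxide occurs on the convex face, syn to that methyl and away from the oxepane, setting C-6.

Step 8
Reactants: 12 (3R,5aS,6S,9aR)-3-[(tert-butyldimethylsilyl)oxy]-2,2,5a-trimethyl-6-[2-(phenylsulfinyl)ethyl]octahydrobenzo[b]oxepin-7(2H)-one
Product: 13 (3R,5aS,6S,9aR)-3-[(tert-butyldimethylsilyl)oxy]-6-ethenyl-2,2,5a-trimethyloctahydrobenzo[b]oxepin-7(2H)-one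
Conditions: toluene, NaHCO3, 110 °C
Reagents that add atoms: none
Why: Thermal sulfoxide syn-elimination turns the 2-sulfinylethyl group into the vinyl group under neutral conditions that leave C-6 untouched.

Step 9
Reactants: 13 (3R,5aS,6S,9aR)-3-[(tert-butyldimethylsilyl)oxy]-6-ethenyl-2,2,5a-trimethyloctahydrobenzo[b]oxepin-7(2H)-one
Product: 14 (3R,5aS,6S,7R,9aR)-3-[(tert-butyldimethylsilyl)oxy]-6-ethenyl-2,2,5a,7-tetramethyldecahydrobenzo[b]oxepin-7-ol
Conditions: MeMgBr, LaCl3·2LiCl (30 mol %), THF, −20 °C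
Reagents that add atoms: methylmagnesium bromide, SMILES C[Mg]Br
Why: Lewis-acid-assisted Grignard 1,2-addition in which the axial angular methyl and the adjacent vinyl group block one face, so methyl enters from the other and the tertiary hydroxyl ends cis to both (C-7 R).

Step 10
Reactants: 15 acrolein; 16 (3-methylbut-2-en-1-yl)magnesium chloride
Product: 17 4,4-dimethylhexa-1,5-dien-3-ol
Conditions: THF, −78 °C
Reagents that add atoms: none
Why: The allylic Grignard reagent adds 1,2 through its γ-carbon (SE2′, six-membered transition state), building the quaternary gem-dimethyl carbon; the racemic carbinol is oxidised next.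

Step 11
Reactants: 17 4,4-dimethylhexa-1,5-dien-3-ol
Product: 18 4,4-dimethylhexa-1,5-dien-3-one
Conditions: activated MnO2, CH2Cl2, rt
Reagents that add atoms: none
Why: Manganese dioxide oxidation of the allylic alcohol gives the vinyl ketone, used at once as a solution.

Step 12
Reactants: 18 4,4-dimethylhexa-1,5-dien-3-one; 19 methyl 4-oxobutanoate
Product: 20 methyl 8,8-dimethyl-4,7-dioxodec-9-enoate
Conditions: 3-benzyl-5-(2-hydroxyethyl)-4-methylthiazolium chloride (20 mol %), Et3N, EtOH, 70 °C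
Reagents that add atoms: none
Why: Stetter reaction (carbene umpolung of the aldehyde, 1,4-addition to the vinyl ketone) gives the 1,4-diketone; the neopentyl vinyl group is not an acceptor.

Step 13
Reactants: 20 methyl 8,8-dimethyl-4,7-dioxodec-9-enoate
Product: 21 methyl 2-[2-(2-methylbut-3-en-2-yl)-5-oxocyclopent-1-en-1-yl]acetate
Conditions: NaOMe (cat.), MeOH, 65 °C
Reagents that add atoms: none
Why: Intramolecular aldol condensation, in which only the C-3 enolate attacking the C-7 ketone gives a five-membered ring, forms the tetrasubstituted cyclopentenone.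

Step 14
Reactants: 21 methyl 2-[2-(2-methylbut-3-en-2-yl)-5-oxocyclopent-1-en-1-yl]acetate
Product: 22 methyl 2-[(5S)-5-hydroxy-5-methyl-2-(2-methylbut-3-en-2-yl)cyclopent-1-en-1-yl]acetate
Conditions: Me2Zn, Ti(OiPr)4, bis(hydroxycamphorsulfonamide) ligand of trans-cyclohexane-1,2-diamine (10 mol %, enantiomer giving Re-face attack), toluene, rt
Reagents that add atoms: dimethylzinc, SMILES C[Zn]C
Why: Catalytic enantioselective 1,2-addition of dimethylzinc to the α-substituted cyclic enone (titanium bis(sulfonamide) diol catalysis) delivers methyl to the Re face and sets C-1 as S; the ester is inert.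

Step 15
Reactants: 22 methyl 2-[(5S)-5-hydroxy-5-methyl-2-(2-methylbut-3-en-2-yl)cyclopent-1-en-1-yl]acetate
Product: 24 1-[(5S)-5-hydroxy-5-methyl-2-(2-methylbut-3-en-2-yl)cyclopent-1-en-1-yl]-3-methylbut-3-en-2-one, via Weinreb amide 23 (not isolated)
Conditions: MeNHOMe·HCl, i-PrMgCl, THF, −20 °C; then isopropenylmagnesium bromide, 0 °C; aq. NH4Cl
Reagents that add atoms: isopropenylmagnesium bromide, SMILES CC(=C)[Mg]Br
Why: In-situ Weinreb amide formation followed by Grignard addition to the stable magnesium chelate gives the isopropenyl ketone without over-addition; the tertiary alcohol is carried as its alkoxide.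

Step 16
Reactants: 24 1-[(5S)-5-hydroxy-5-methyl-2-(2-methylbut-3-en-2-yl)cyclopent-1-en-1-yl]-3-methylbut-3-en-2-one
Product: 25 (1S)-1-hydroxy-1,4,4,6-tetramethyl-2,3,4,8-tetrahydroazulen-7(1H)-one
Conditions: second-generation Hoveyda–Grubbs catalyst (7.5 mol %), toluene (5 mM), 80 °C
Reagents that add atoms: none
Why: Ring-closing metathesis between the neopentyl vinyl group and the methacryloyl alkene, held cis on the cyclopentene, closes the seven-membered ring as the trisubstituted enone.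

Step 17
Reactants: 25 (1S)-1-hydroxy-1,4,4,6-tetramethyl-2,3,4,8-tetrahydroazulen-7(1H)-one
Product: 26 (1S,3aS,8aS)-1-hydroxy-1,4,4,6-tetramethyl-2,3,3a,4,8,8a-hexahydroazulen-7(1H)-one
Conditions: [Ir(cod)(PCy3)(py)]PF6 (10 mol %), H2 (50 bar), CH2Cl2, rt
Reagents that add atoms: none
Why: Hydroxyl-directed hydrogenation with a Crabtree-type cationic iridium catalyst adds both hydrogens to the tetrasubstituted ring-fusion alkene on the face of the tertiary OH, giving the cis fusion (3aS,8aS) and leaving the hindered enone alkene.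

Step 18
Reactants: 26 (1S,3aS,8aS)-1-hydroxy-1,4,4,6-tetramethyl-2,3,3a,4,8,8a-hexahydroazulen-7(1H)-one
Product: 27 (1S,3aS,7R,8aS)-1,4,4,6-tetramethyl-1,2,3,3a,4,7,8,8a-octahydroazulene-1,7-diol
Conditions: NaBH4, CeCl3·7H2O, MeOH, −78 °C
Reagents that add atoms: none
Why: Luche 1,2-reduction with hydride attack from the convex face (the side of the ring-fusion hydrogens) puts the allylic hydroxyl on the concave face, cis to the five-membered ring (C-7 R).

Step 19
Reactants: 27 (1S,3aS,7R,8aS)-1,4,4,6-tetramethyl-1,2,3,3a,4,7,8,8a-octahydroazulene-1,7-diol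
Product: 28 (1S,3aS,7R,8aS)-1-hydroxy-1,4,4,6-tetramethyl-1,2,3,3a,4,7,8,8a-octahydroazulen-7-yl 2-(diphenylphosphanyl)benzoate
Conditions: 2-(diphenylphosphanyl)benzoic acid, DCC, DMAP (cat.), CH2Cl2, rt, argon
Reagents that add atoms: 2-(diphenylphosphanyl)benzoic acid, SMILES OC(=O)c1ccccc1P(c1ccccc1)c1ccccc1
Why: Steglich esterification acylates only the secondary allylic alcohol (the tertiary one is inert) and installs the phosphine-bearing leaving group with the C-7 configuration unchanged.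

Step 20
Reactants: 14 (3R,5aS,6S,7R,9aR)-3-[(tert-butyldimethylsilyl)oxy]-6-ethenyl-2,2,5a,7-tetramethyldecahydrobenzo[b]oxepin-7-ol; 28 (1S,3aS,7R,8aS)-1-hydroxy-1,4,4,6-tetramethyl-1,2,3,3a,4,7,8,8a-octahydroazulen-7-yl 2-(diphenylphosphanyl)benzoate
Product: 30 (3R,5aS,6S,7R,9aR)-3-[(tert-butyldimethylsilyl)oxy]-6-{2-[(1S,3aS,5R,8aS)-1-hydroxy-1,4,4,6-tetramethyl-1,2,3,3a,4,5,8,8a-octahydroazulen-5-yl]ethyl}-2,2,5a,7-tetramethyldecahydrobenzo[b]oxepin-7-ol, via alkylborane 29 (not isolated)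
Conditions: 14, 9-BBN dimer, THF, 60 °C; then t-BuOK (1.0 equiv), CuBr·SMe2 (10 mol %), 28, THF, 0 → 40 °C
Reagents that add atoms: none
Why: Proposed new method: a copper-catalysed, leaving-group-directed syn-SN2′ allyl–alkyl coupling of a B-alkyl-9-BBN reagent, in which anti-Markovnikov hydroboration of the vinyl group gives the primary alkylborane, tert-butoxide forms the borate that transmetalates to monovalent copper, the alkylcopper is held by the ortho-phosphanyl group of the benzoate and so attacks the γ-carbon (azulene C-5) on the face of the C–O bond, and reductive elimination from the trivalent copper allyl species forms the C5–CH2 bond, moves the alkene to C6=C7 and sets C-5 as R by 1,3-chirality transfer; the closest known reaction types are the copper-catalysed γ-selective coupling of alkyl-9-BBN reagents with allylic phosphates (anti) and the ortho-diphenylphosphanylbenzoate-directed syn allylic substitution with Grignard reagents.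

Step 21
Reactants: 30 the TBS ether from step 20
Product: 31 (3R,5aS,6S,7R,9aR)-6-{2-[(1S,3aS,5R,8aS)-1-hydroxy-1,4,4,6-tetramethyl-1,2,3,3a,4,5,8,8a-octahydroazulen-5-yl]ethyl}-2,2,5a,7-tetramethyldecahydrobenzo[b]oxepine-3,7-diol
Conditions: TBAF, THF, 50 °C
Reagents that add atoms: none
Why: Fluoride-mediated desilylation frees the C-3 hydroxyl; no other group is fluoride-labile.

Step 22
Reactants: 31 the triol from step 21
Product: 32 (5aS,6S,7R,9aR)-7-hydroxy-6-{2-[(1S,3aS,5R,8aS)-1-hydroxy-1,4,4,6-tetramethyl-1,2,3,3a,4,5,8,8a-octahydroazulen-5-yl]ethyl}-2,2,5a,7-tetramethyloctahydrobenzo[b]oxepin-3(2H)-one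
Conditions: Dess–Martin periodinane, NaHCO3, CH2Cl2, 0 °C → rt
Reagents that add atoms: none
Why: Dess–Martin oxidation converts the only secondary alcohol into the oxepanone ketone, leaving both tertiary alcohols and the alkene untouched, to give the target.

## Compound list

1 | 1,4-dioxaspiro[4.5]dec-6-en-8-one | O=C1C=CC2(CC1)OCCO2 | starting material
2 | 7-iodo-1,4-dioxaspiro[4.5]dec-6-en-8-one | O=C1C(I)=CC2(CC1)OCCO2 | intermediate
3 | (8R)-7-iodo-1,4-dioxaspiro[4.5]dec-6-en-8-ol | O[C@@H]1CCC2(OCCO2)C=C1I | intermediate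
4 | 4-methylpenta-1,3-diene | C=CC=C(C)C | starting material
5 | 9-(4-methylpent-3-en-1-yl)-9-borabicyclo[3.3.1]nonane | CC(C)=CCCB1C2CCCC1CCC2 | intermediate
6 | (8R)-7-(4-methylpent-3-en-1-yl)-1,4-dioxaspiro[4.5]dec-6-en-8-ol | O[C@@H]1CCC2(OCCO2)C=C1CCC=C(C)C | intermediate
7 | (4R)-4-hydroxy-3-(4-methylpent-3-en-1-yl)cyclohex-2-en-1-one | O[C@@H]1CCC(=O)C=C1CCC=C(C)C | intermediate
8 | (4R)-3-{2-[(2R)-3,3-dimethyloxiran-2-yl]ethyl}-4-hydroxycyclohex-2-en-1-one | O[C@@H]1CCC(=O)C=C1CC[C@H]1OC1(C)C | intermediate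
9 | (3R,9aR)-3-hydroxy-2,2-dimethyl-2,3,4,5,9,9a-hexahydrobenzo[b]oxepin-7(8H)-one | O=C1C=C2CC[C@@H](O)C(C)(C)O[C@@H]2CC1 | intermediate
10 | (3R,9aR)-3-[(tert-butyldimethylsilyl)oxy]-2,2-dimethyl-2,3,4,5,9,9a-hexahydrobenzo[b]oxepin-7(8H)-one | O=C1C=C2CC[C@@H](O[Si](C)(C)C(C)(C)C)C(C)(C)O[C@@H]2CC1 | intermediate
11 | lithium (3R,5aS,9aR)-3-[(tert-butyldimethylsilyl)oxy]-2,2,5a-trimethyl-2,3,4,5,5a,8,9,9a-octahydrobenzo[b]oxepin-7-olate | [Li]OC1=C[C@]2(C)CC[C@@H](O[Si](C)(C)C(C)(C)C)C(C)(C)O[C@@H]2CC1 | intermediate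
12 | (3R,5aS,6S,9aR)-3-[(tert-butyldimethylsilyl)oxy]-2,2,5a-trimethyl-6-[2-(phenylsulfinyl)ethyl]octahydrobenzo[b]oxepin-7(2H)-one (sulfur epimers) | O=S(c1ccccc1)CC[C@H]1[C@]2(C)CC[C@@H](O[Si](C)(C)C(C)(C)C)C(C)(C)O[C@@H]2CCC1=O | intermediate
13 | (3R,5aS,6S,9aR)-3-[(tert-butyldimethylsilyl)oxy]-6-ethenyl-2,2,5a-trimethyloctahydrobenzo[b]oxepin-7(2H)-one | C=C[C@H]1[C@]2(C)CC[C@@H](O[Si](C)(C)C(C)(C)C)C(C)(C)O[C@@H]2CCC1=O | intermediate
14 | (3R,5aS,6S,7R,9aR)-3-[(tert-butyldimethylsilyl)oxy]-6-ethenyl-2,2,5a,7-tetramethyldecahydrobenzo[b]oxepin-7-ol | C=C[C@H]1[C@]2(C)CC[C@@H](O[Si](C)(C)C(C)(C)C)C(C)(C)O[C@@H]2CC[C@@]1(C)O | intermediate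
15 | acrolein (prop-2-enal) | C=CC=O | starting material
16 | (3-methylbut-2-en-1-yl)magnesium chloride | CC(C)=CC[Mg]Cl | starting material
17 | 4,4-dimethylhexa-1,5-dien-3-ol (racemic) | C=CC(O)C(C)(C)C=C | intermediate
18 | 4,4-dimethylhexa-1,5-dien-3-one | C=CC(=O)C(C)(C)C=C | intermediate
19 | methyl 4-oxobutanoate | COC(=O)CCC=O | starting material
20 | methyl 8,8-dimethyl-4,7-dioxodec-9-enoate | COC(=O)CCC(=O)CCC(=O)C(C)(C)C=C | intermediate
21 | methyl 2-[2-(2-methylbut-3-en-2-yl)-5-oxocyclopent-1-en-1-yl]acetate | COC(=O)CC1=C(CCC1=O)C(C)(C)C=C | intermediate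
22 | methyl 2-[(5S)-5-hydroxy-5-methyl-2-(2-methylbut-3-en-2-yl)cyclopent-1-en-1-yl]acetate | COC(=O)CC1=C(CC[C@]1(C)O)C(C)(C)C=C | intermediate
23 | 2-[(5S)-5-hydroxy-5-methyl-2-(2-methylbut-3-en-2-yl)cyclopent-1-en-1-yl]-N-methoxy-N-methylacetamide | CON(C)C(=O)CC1=C(CC[C@]1(C)O)C(C)(C)C=C | intermediate
24 | 1-[(5S)-5-hydroxy-5-methyl-2-(2-methylbut-3-en-2-yl)cyclopent-1-en-1-yl]-3-methylbut-3-en-2-one | CC(=C)C(=O)CC1=C(CC[C@]1(C)O)C(C)(C)C=C | intermediate
25 | (1S)-1-hydroxy-1,4,4,6-tetramethyl-2,3,4,8-tetrahydroazulen-7(1H)-one | CC1=CC(C)(C)C2=C(CC1=O)[C@@](C)(O)CC2 | intermediate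
26 | (1S,3aS,8aS)-1-hydroxy-1,4,4,6-tetramethyl-2,3,3a,4,8,8a-hexahydroazulen-7(1H)-one (cis-fused, OH on the face of the ring-fusion hydrogens) | CC1=CC(C)(C)[C@H]2CC[C@](C)(O)[C@H]2CC1=O | intermediate
27 | (1S,3aS,7R,8aS)-1,4,4,6-tetramethyl-1,2,3,3a,4,7,8,8a-octahydroazulene-1,7-diol | CC1=CC(C)(C)[C@H]2CC[C@](C)(O)[C@H]2C[C@H]1O | intermediate
28 | (1S,3aS,7R,8aS)-1-hydroxy-1,4,4,6-tetramethyl-1,2,3,3a,4,7,8,8a-octahydroazulen-7-yl 2-(diphenylphosphanyl)benzoate (7-O-ester of 27) | CC1=CC(C)(C)[C@H]2CC[C@](C)(O)[C@H]2C[C@H]1OC(=O)c1ccccc1P(c1ccccc1)c1ccccc1 | intermediate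
29 | 9-{2-[(3R,5aS,6S,7R,9aR)-3-[(tert-butyldimethylsilyl)oxy]-7-hydroxy-2,2,5a,7-tetramethyldecahydrobenzo[b]oxepin-6-yl]ethyl}-9-borabicyclo[3.3.1]nonane | C1CC2CCCC(C1)B2CC[C@H]1[C@]2(C)CC[C@@H](O[Si](C)(C)C(C)(C)C)C(C)(C)O[C@@H]2CC[C@@]1(C)O | intermediate
30 | (3R,5aS,6S,7R,9aR)-3-[(tert-butyldimethylsilyl)oxy]-6-{2-[(1S,3aS,5R,8aS)-1-hydroxy-1,4,4,6-tetramethyl-1,2,3,3a,4,5,8,8a-octahydroazulen-5-yl]ethyl}-2,2,5a,7-tetramethyldecahydrobenzo[b]oxepin-7-ol | CC1=CC[C@H]2[C@H](CC[C@]2(C)O)C(C)(C)[C@@H]1CC[C@H]1[C@]2(C)CC[C@@H](O[Si](C)(C)C(C)(C)C)C(C)(C)O[C@@H]2CC[C@@]1(C)O | intermediate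
31 | (3R,5aS,6S,7R,9aR)-6-{2-[(1S,3aS,5R,8aS)-1-hydroxy-1,4,4,6-tetramethyl-1,2,3,3a,4,5,8,8a-octahydroazulen-5-yl]ethyl}-2,2,5a,7-tetramethyldecahydrobenzo[b]oxepine-3,7-diol | CC1=CC[C@H]2[C@H](CC[C@]2(C)O)C(C)(C)[C@@H]1CC[C@H]1[C@]2(C)CC[C@@H](O)C(C)(C)O[C@@H]2CC[C@@]1(C)O | intermediate
32 | (5aS,6S,7R,9aR)-7-hydroxy-6-{2-[(1S,3aS,5R,8aS)-1-hydroxy-1,4,4,6-tetramethyl-1,2,3,3a,4,5,8,8a-octahydroazulen-5-yl]ethyl}-2,2,5a,7-tetramethyloctahydrobenzo[b]oxepin-3(2H)-one | CC1=CC[C@H]2[C@H](CC[C@]2(C)O)C(C)(C)[C@@H]1CC[C@H]1[C@]2(C)CCC(=O)C(C)(C)O[C@@H]2CC[C@@]1(C)O | target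

## Step count and risks

Total step count: 22. Longest linear sequence: 13 steps (steps 10–19, then 20–22).

The three steps most likely to fail:

**Step 20 (the proposed new coupling).** The uncertain points are B-to-Cu transmetalation in the presence of the phosphine ester and attack at the neopentylic γ-carbon. The fallback uses only known reactions, sets out from enone 10 and diol 27, and comes back at 30. Diol 27 is acylated on the secondary hydroxyl with acryloyl chloride (Et3N, CH2Cl2, −20 °C) to give the acrylate F5. The lithium enolate 11, made from 10 with Me2CuLi as in step 7, is added to F5 (THF, −78 °C, Michael addition) to give the keto ester F6. Ireland–Claisen rearrangement (KHMDS, TMSCl, THF/toluene, −78 → 80 °C, then dilute HCl) transfers the allyl unit suprafacially to C-5 and gives the γ,δ-unsaturated keto acid F7. Barton decarboxylation through the N-acyloxy-2-thiopyridone F8 (t-BuSH, visible light) gives the ketone F9. MeMgBr with LaCl3·2LiCl as in step 9 then gives 30.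

**Step 6 (7-endo epoxide opening).** The hydroxyl may instead attack the secondary epoxide carbon (6-exo). The fallback sets out from ketal alcohol 6 and comes back at 9. Intramolecular alkoxymercuration of 6 (Hg(OCOCF3)2, NaHCO3, CH2Cl2, −20 °C) forms the ether bond under Markovnikov control and gives the organomercurial trifluoroacetate F1. Oxidative demercuration (NaBH4, O2, DMF) gives the ketal-protected oxepanol F2 as both C-3 epimers. Aqueous HCl in THF removes the ketal and returns 9 as a C-3 epimer mixture, which does not matter because C-3 ends as the ketone.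

**Step 17 (directed hydrogenation of the hindered tetrasubstituted alkene).** The fallback sets out from 25 and comes back at 26. Both C=C bonds are hydrogenated over 5% Rh on Al2O3 (H2 80 bar, EtOAc), where hydroxyl anchoring to the surface gives the same cis fusion, to the saturated hydroxy ketone F3. TMSCl, NaI and Et3N in MeCN give the more substituted silyl enol ether, silylated also on the tertiary alcohol, F4. Saegusa–Ito oxidation (Pd(OAc)2, MeCN) followed by K2CO3 in MeOH restores the enone and the free alcohol, 26.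

Further compounds
F1 | step 6 | [(9aR)-2,2-dimethyl-2,3,4,5,9,9a-hexahydro-8H-spiro[benzo[b]oxepine-7,2'-[1,3]dioxolan]-3-yl]mercury trifluoroacetate (C-3 epimers) | CC1(C)O[C@@H]2CCC3(OCCO3)C=C2CCC1[Hg]OC(=O)C(F)(F)F
F2 | step 6 | (9aR)-2,2-dimethyl-2,3,4,5,9,9a-hexahydro-8H-spiro[benzo[b]oxepine-7,2'-[1,3]dioxolan]-3-ol (C-3 epimers) | CC1(C)O[C@@H]2CCC3(OCCO3)C=C2CCC1O
F3 | step 17 | (1S,3aS,8aS)-1-hydroxy-1,4,4,6-tetramethyloctahydroazulen-7(1H)-one (C-6 epimers) | CC1CC(C)(C)[C@H]2CC[C@](C)(O)[C@H]2CC1=O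
F4 | step 17 | (1S,3aS,8aS)-1,4,4,6-tetramethyl-1,7-bis(trimethylsilyloxy)-1,2,3,3a,4,5,8,8a-octahydroazulene | CC=1CC(C)(C)[C@H]2CC[C@](C)(O[Si](C)(C)C)[C@H]2CC=1O[Si](C)(C)C
F5 | step 20 | (1S,3aS,7R,8aS)-1-hydroxy-1,4,4,6-tetramethyl-1,2,3,3a,4,7,8,8a-octahydroazulen-7-yl acrylate | CC1=CC(C)(C)[C@H]2CC[C@](C)(O)[C@H]2C[C@H]1OC(=O)C=C
F6 | step 20 | (1S,3aS,7R,8aS)-1-hydroxy-1,4,4,6-tetramethyl-1,2,3,3a,4,7,8,8a-octahydroazulen-7-yl 3-[(3R,5aS,6S,9aR)-3-[(tert-butyldimethylsilyl)oxy]-2,2,5a-trimethyl-7-oxodecahydrobenzo[b]oxepin-6-yl]propanoate | CC1=CC(C)(C)[C@H]2CC[C@](C)(O)[C@H]2C[C@H]1OC(=O)CC[C@H]1[C@]2(C)CC[C@@H](O[Si](C)(C)C(C)(C)C)C(C)(C)O[C@@H]2CCC1=O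
F7 | step 20 | 3-[(3R,5aS,6S,9aR)-3-[(tert-butyldimethylsilyl)oxy]-2,2,5a-trimethyl-7-oxodecahydrobenzo[b]oxepin-6-yl]-2-[(1S,3aS,5R,8aS)-1-hydroxy-1,4,4,6-tetramethyl-1,2,3,3a,4,5,8,8a-octahydroazulen-5-yl]propanoic acid (C-2 epimers) | CC1=CC[C@H]2[C@H](CC[C@]2(C)O)C(C)(C)[C@@H]1C(C(=O)O)C[C@H]1[C@]2(C)CC[C@@H](O[Si](C)(C)C(C)(C)C)C(C)(C)O[C@@H]2CCC1=O
F8 | step 20 | 2-thioxopyridin-1(2H)-yl ester of F7 | CC1=CC[C@H]2[C@H](CC[C@]2(C)O)C(C)(C)[C@@H]1C(C(=O)ON1C=CC=CC1=S)C[C@H]1[C@]2(C)CC[C@@H](O[Si](C)(C)C(C)(C)C)C(C)(C)O[C@@H]2CCC1=O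
F9 | step 20 | (3R,5aS,6S,9aR)-3-[(tert-butyldimethylsilyl)oxy]-6-{2-[(1S,3aS,5R,8aS)-1-hydroxy-1,4,4,6-tetramethyl-1,2,3,3a,4,5,8,8a-octahydroazulen-5-yl]ethyl}-2,2,5a-trimethyloctahydrobenzo[b]oxepin-7(2H)-one | CC1=CC[C@H]2[C@H](CC[C@]2(C)O)C(C)(C)[C@@H]1CC[C@H]1[C@]2(C)CC[C@@H](O[Si](C)(C)C(C)(C)C)C(C)(C)O[C@@H]2CCC1=O
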